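**Plan**

1. Locants follow ligustilide numbering: unit A is C1–C8, the bicyclic unit B is primed. Retrosynthesis: C6'–OH comes from ketone 21. The cyclohexanone ring C6–C7–C4'–C5'–C6'–C7' of 21 is then cut at C6'–C5' and C7–C4' and C6'–C7 is rejoined. This gives cyclobutanone 20 (ring C6'–C7–C6–C7', cis-fused to ring A), whose C7' carries a butenolide with the vinyl group C4'=C5' on C3a'.
2. Enabling feature: in that six-membered ring the oxygen sits on C6' next to C5'H2–C4'H, and this two-carbon unit is a vinyl group of the unit-B butenolide. C7 is allylic to C3a=C7a, so the acyl–C7 bond of a cyclobutanone can open and take up the vinyl group. The ring grows from four to six atoms and the bicyclo[2.2.2]octenone closes in the same step.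
3. 20 is cut at C7'–C7a' (ketone α-alkenylation with bromobutenolide 7). Cyclobutanone 17 is cut at C6'–C7' and C6–C7 (intramolecular keteniminium–alkene [2+2] of amide 14). Both butenolides come from dibromide 5 by site-selective cross-couplings.
4. Forward order: butenolides, then ring A and the cyclobutanone together (step 6), then union of the halves (step 7), then ring expansion to the bridged cyclohexanone (step 8), then reduction (step 9).
5. Stereochemistry: C6/C7 from the C2-symmetric pyrrolidine auxiliary in the [2+2] (cis fusion); C7' exo by thermodynamic control; C4' and the anti relation of ring A to the C3a'=C7a' bridge from retention at C7 in the insertion; C6' from hydride attack on the face away from ring A; both butylidenes Z from β-elimination under thermodynamic control.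

Key step: step 8

Assumption: (2R,5R)-2,5-dimethylpyrrolidine is taken to induce the (6R,7S) configuration of 17; if the opposite sense is found, the (2S,5S) amine is used instead.

**Route**

Step 1
Reactants: 1 3,4-dibromofuran-2(5H)-one; 2 butanal
Product: 5 (5Z)-3,4-dibromo-5-butylidenefuran-2(5H)-one, via silyloxyfuran 3 (not isolated), via silylated aldol adduct 4 (not isolated)
Conditions: TBSOTf, i-Pr2NEt, CH2Cl2, −78 °C; 2, −78 °C; then DBU, −78 °C to rt
Reagents that add atoms: none
Why: The silyloxyfuran formed in the flask should add to butanal at C5 in a vinylogous Mukaiyama aldol reaction, and DBU then removes the silyloxy group by E1cB β-elimination, which should give the Z-butylidene (propyl away from the C4 bromine) under thermodynamic control; no stereocentre remains.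

Step 2
Reactants: 5 (5Z)-3,4-dibromo-5-butylidenefuran-2(5H)-one; 6 tributyl(ethenyl)stannane
Product: 7 (5Z)-3-bromo-5-butylidene-4-ethenylfuran-2(5H)-one
Conditions: Pd(PPh3)4 (5 mol%), toluene, 80 °C
Reagents that add atoms: none
Why: Stille coupling; oxidative addition of zerovalent palladium is faster at the β-carbon C4–Br of a 3,4-dibromobutenolide than at the α-carbon C3–Br, so one equivalent of stannane should give the 4-vinyl compound with the C3 bromide kept.

Step 3
Reactants: 5 (5Z)-3,4-dibromo-5-butylidenefuran-2(5H)-one; 8 but-3-en-1-ylzinc bromide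
Product: 9 (5Z)-3-bromo-4-(but-3-en-1-yl)-5-butylidenefuran-2(5H)-one
Conditions: PdCl2(dppf) (3 mol%), THF, 0 °C to rt
Reagents that add atoms: none
Why: Negishi coupling with the same C4-over-C3 site selectivity; the alkylzinc halide is too mild to attack the enol lactone and the bidentate ligand suppresses β-hydride elimination.

Step 4
Reactants: 10 bromoacetyl bromide; 11 (2R,5R)-2,5-dimethylpyrrolidine
Product: 12 2-bromo-1-[(2R,5R)-2,5-dimethylpyrrolidin-1-yl]ethan-1-one
Conditions: Et3N, CH2Cl2, 0 °C
Reagents that add atoms: none
Why: N-Acylation of the secondary amine (Schotten–Baumann type) by the acyl bromide, which reacts far faster than the alkyl bromide; the stereocentres of the amine are untouched.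

Step 5
Reactants: 12 2-bromo-1-[(2R,5R)-2,5-dimethylpyrrolidin-1-yl]ethan-1-one; 9 (5Z)-3-bromo-4-(but-3-en-1-yl)-5-butylidenefuran-2(5H)-one
Product: 14 2-[(5Z)-4-(but-3-en-1-yl)-5-butylidene-2-oxo-2,5-dihydrofuran-3-yl]-1-[(2R,5R)-2,5-dimethylpyrrolidin-1-yl]ethan-1-one, via Reformatsky reagent 13 (not isolated)
Conditions: Zn dust (Me3SiCl-activated), THF, rt; then 9, Pd(dba)2 (5 mol%), P(t-Bu)3 (10 mol%), THF, rt to 50 °C
Reagents that add atoms: none
Why: Zinc insertion gives the Reformatsky reagent, and its palladium-catalysed coupling with the vinyl bromide (α-alkenylation of a zinc amide enolate) should form the C7–C7a bond, since the reagent tolerates the lactone and the bulky electron-rich phosphine activates the α-bromide.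

Step 6
Reactants: 14 2-[(5Z)-4-(but-3-en-1-yl)-5-butylidene-2-oxo-2,5-dihydrofuran-3-yl]-1-[(2R,5R)-2,5-dimethylpyrrolidin-1-yl]ethan-1-one
Product: 17 (3Z,6R,7S)-3-butylidene-4,5,6,7-tetrahydro-2-benzofuran-1(3H)-one bridged from C7 to C6 by –C(=O)–CH2– (carbonyl C6' on C7, methylene C7' on C6; cis-fused cyclobutanone), via keteniminium triflate 15 (not isolated), via cyclobutaniminium triflate 16 (not isolated)
Conditions: Tf2O, 2,4,6-collidine, ClCH2CH2Cl, 0 °C to 80 °C; then aq. NaHCO3, rt
Reagents that add atoms: water, O
Why: Tf2O and collidine should turn the tertiary amide into a conjugated keteniminium ion whose central carbon bonds to the terminal alkene carbon while C7 closes onto the internal one through the cis C3a=C7a tether (intramolecular keteniminium–alkene [2+2]), and hydrolysis then gives the ketone with its carbonyl on C7; the cis fusion follows from suprafacial closure and the absolute configuration at C6/C7 from the C2-symmetric auxiliary, whose methyl groups shield one face of the keteniminium.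

Step 7
Reactants: 17 cis-fused cyclobutanone (6R,7S); 7 (5Z)-3-bromo-5-butylidene-4-ethenylfuran-2(5H)-one
Product: 20 (6S,7S,7'S)-cyclobutanone 17 carrying on C7' the (5Z)-5-butylidene-4-ethenyl-2-oxo-2,5-dihydrofuran-3-yl group, trans to C5, via lithium enolate 18 (not isolated), via zinc enolate 19 (not isolated)
Conditions: LiN(SiMe3)2, THF, −78 °C; ZnCl2, −78 to 0 °C; then 7, Pd(dba)2 (5 mol%), P(t-Bu)3 (10 mol%), THF, rt
Reagents that add atoms: none
Why: Kinetic deprotonation at the unhindered methylene C7', transmetalation to the soft zinc enolate and palladium-catalysed ketone α-alkenylation with the α-bromobutenolide should join the halves at C7'–C7a'; the new C7' centre forms on the convex face, trans to C5, and being enolisable it can settle to this more stable exo epimer.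

Step 8
Reactants: 20 cyclobutanone with the vinylbutenolide on C7' (6S,7S,7'S)
Product: 21 (6S,7R,4'R,7'S)-6'-oxo bis(butylidenephthalide) with bonds C6–C7' and C7–C4' (bicyclo[2.2.2]oct-2-en-5-one core C7'/C7a'=C3a'/C4'/C5'/C6'(=O)/C6/C7), ring A anti to the C3a'=C7a' bridge
Conditions: Ni(cod)2 (10 mol%), PCy3 (20 mol%), toluene, 60–90 °C
Reagents that add atoms: none
Why: Proposed new method: zerovalent nickel should bind the cyclobutanone carbonyl and the s-cis dienyl lactone (C5'=C4'–C3a'=C7a') held over its exo face, couple C6' with the diene terminus C5' by oxidative cyclisation to a catalyst-bound alkoxide that is an allyl/dienolate ligand at C4', open the strained ring by β-carbon elimination of the acyl–C7 bond (C7 becoming a second allyl ligand through C7a=C3a), and close C7–C4' by reductive elimination with release of the catalyst. The closest known reaction type is the nickel-catalysed intramolecular alkene insertion into cyclobutanones that converts 3-(2-vinylaryl)cyclobutanones into benzobicyclo[2.2.2]octenones, together with nickel-mediated carbonyl–1,3-diene oxidative cyclisation; new here are the tether on the α-carbon and the diene as partner. Two rings close: the carbocycle C6'–C7'–C7a'–C3a'–C4'–C5' by 6-endo attack of the carbonyl carbon on the vinyl terminus, and the cyclohexanone C6'–C5'–C4'–C7–C6–C7' by two-atom expansion of the cyclobutanone (formal 4+2). C4' is the only new stereocentre and is fixed by the bridged geometry; C7 reacts with retention because elimination and C–C coupling take place on the same face of its allyl unit, and C6 and C7' are untouched, so the trans relation of the butenolide to ring A in 20 becomes the anti relation of ring A to the C3a'=C7a' bridge. The step needs cleavage of C6'–C7 and not C6'–C7' (secured by allylic stabilisation at C7 and because coupling from C7' would have to close a four-membered ring) and bonding of C6' to the terminal, not the internal, vinyl carbon (secured by conjugation of the vinyl group with the butenolide, which makes C5' a diene terminus).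

Step 9
Reactants: 21 bicyclic ketone (6S,7R,4'R,7'S)
Product: 22 CNP0289078.2, (6S,7R,4'R,6'R,7'S)-6'-hydroxy compound
Conditions: NaBH4, CeCl3·7H2O, MeOH/THF, −78 °C
Reagents that add atoms: none
Why: Luche-type 1,2-reduction of the isolated ketone should be much faster than attack on the two conjugated enol lactones, and hydride should add to C6' from the open face beside the C3a'=C7a' bridge because the other face is blocked by C5H2 and C7a of ring A, which places the hydroxyl syn to ring A (6'R).

**Compound list**

1 | 3,4-dibromofuran-2(5H)-one | O=C1OCC(Br)=C1Br | starting material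
2 | butanal | CCCC=O | starting material
3 | 3,4-dibromo-2-(tert-butyldimethylsilyloxy)furan | CC(C)(C)[Si](C)(C)Oc1occ(Br)c1Br | intermediate (not isolated)
4 | 3,4-dibromo-5-[1-(tert-butyldimethylsilyloxy)butyl]furan-2(5H)-one, diastereomer mixture | CCCC(O[Si](C)(C)C(C)(C)C)C1OC(=O)C(Br)=C1Br | intermediate (not isolated)
5 | (5Z)-3,4-dibromo-5-butylidenefuran-2(5H)-one | CCC/C=C1\OC(=O)C(Br)=C1Br | intermediate
6 | tributyl(ethenyl)stannane | C=C[Sn](CCCC)(CCCC)CCCC | starting material
7 | (5Z)-3-bromo-5-butylidene-4-ethenylfuran-2(5H)-one | CCC/C=C1\OC(=O)C(Br)=C1C=C | intermediate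
8 | but-3-en-1-ylzinc bromide | C=CCC[Zn]Br | starting material
9 | (5Z)-3-bromo-4-(but-3-en-1-yl)-5-butylidenefuran-2(5H)-one | CCC/C=C1\OC(=O)C(Br)=C1CCC=C | intermediate
10 | bromoacetyl bromide | BrCC(Br)=O | starting material
11 | (2R,5R)-2,5-dimethylpyrrolidine | C[C@@H]1CC[C@@H](C)N1 | starting material
12 | 2-bromo-1-[(2R,5R)-2,5-dimethylpyrrolidin-1-yl]ethan-1-one | O=C(CBr)N1[C@H](C)CC[C@H]1C | intermediate
13 | bromo{2-[(2R,5R)-2,5-dimethylpyrrolidin-1-yl]-2-oxoethyl}zinc | O=C(C[Zn]Br)N1[C@H](C)CC[C@H]1C | intermediate (not isolated)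
14 | 2-[(5Z)-4-(but-3-en-1-yl)-5-butylidene-2-oxo-2,5-dihydrofuran-3-yl]-1-[(2R,5R)-2,5-dimethylpyrrolidin-1-yl]ethan-1-one | CCC/C=C1\OC(=O)C(CC(=O)N2[C@H](C)CC[C@H]2C)=C1CCC=C | intermediate
15 | (2R,5R)-1-{2-[(5Z)-4-(but-3-en-1-yl)-5-butylidene-2-oxo-2,5-dihydrofuran-3-yl]ethenylidene}-2,5-dimethylpyrrolidin-1-ium triflate | CCC/C=C1\OC(=O)C(C=C=[N+]2[C@H](C)CC[C@H]2C)=C1CCC=C.[O-]S(=O)(=O)C(F)(F)F | intermediate (not isolated)
16 | cyclobutaniminium triflate: 17 with C6'=O replaced by C6'=N+ of the (2R,5R)-2,5-dimethylpyrrolidinium | CCC/C=C1\OC(=O)C2=C1CC[C@@H]3CC(=[N+]4[C@H](C)CC[C@H]4C)[C@@H]32.[O-]S(=O)(=O)C(F)(F)F | intermediate (not isolated)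
17 | (3Z,6R,7S)-3-butylidene-4,5,6,7-tetrahydro-2-benzofuran-1(3H)-one with a cis-fused cyclobutanone on C6–C7 (C6'=O on C7, C7'H2 on C6) | CCC/C=C1\OC(=O)C2=C1CC[C@@H]3CC(=O)[C@@H]32 | intermediate
18 | lithium enolate of 17 (C6'–O–Li, C6'=C7') | CCC/C=C1\OC(=O)C2=C1CC[C@@H]3C=C(O[Li])[C@@H]32 | intermediate (not isolated)
19 | chlorozinc enolate of 17 | CCC/C=C1\OC(=O)C2=C1CC[C@@H]3C=C(O[Zn]Cl)[C@@H]32 | intermediate (not isolated)
20 | (6S,7S,7'S)-17 bearing on C7' the (5Z)-5-butylidene-4-ethenyl-2-oxo-2,5-dihydrofuran-3-yl group, trans to C5 | CCC/C=C1\OC(=O)C2=C1CC[C@@H]3[C@@H](C4=C(C=C)/C(=C/CCC)OC4=O)C(=O)[C@@H]32 | intermediate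
21 | (6S,7R,4'R,7'S)-6'-oxo dimer, bonds C6–C7' and C7–C4', bicyclo[2.2.2]octenone core | CCC/C=C1\OC(=O)C2=C1CC[C@@H]1[C@H]3C4=C(/C(=C/CCC)OC4=O)[C@H](CC3=O)[C@H]21 | intermediate
22 | CNP0289078.2, (6S,7R,4'R,6'R,7'S)-6'-hydroxy dimer | CCC/C=C1\OC(=O)C2=C1CC[C@@H]1[C@H]3C4=C(/C(=C/CCC)OC4=O)[C@H](C[C@H]3O)[C@H]21 | target

**Count and risks**

Total steps: 9. Longest linear sequence: 7 steps (steps 1, 3, 5, 6, 7, 8, 9).

Steps most likely to fail:

Step 8 (labelled step). What may go wrong: the catalyst may close a five-membered ring at the internal vinyl carbon (leading to a bicyclo[3.2.1] isomer), may insert into an enol-lactone C–O bond, or the opened bis-allyl intermediate may fail to couple at C7/C4'. The fallback uses known reaction types and runs from 20 back to 21. SmI2 with t-BuOH in THF at −78 °C should join C6' to C5' by ketyl–olefin reductive cyclisation onto the dienyl lactone. Kinetic α-protonation of the samarium dienolate then gives the tertiary cyclobutanol F1, with the alkene moved to C4'=C3a'. Mn(OAc)3·2H2O and Cu(OAc)2 in AcOH at 50 °C should next generate the alkoxy radical. β-Scission of C6'–C7 gives the ketone and an allylic radical at C7, 6-exo addition to C4' closes the cyclohexanone ring, and oxidation of the C3a' radical by divalent copper with loss of the C7a' hydrogen restores the butenolide, giving 21.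

Step 6. What may go wrong: weak facial discrimination by the auxiliary, or loss of the conjugated keteniminium ion to oligomerisation before the alkene reaches it. The fallback runs from 7 back to 17 and builds ring A by a Diels–Alder reaction instead. Hydrodebromination of 7 (HCO2H, Et3N, Pd(OAc)2, PPh3, DMF, 60 °C) gives the diene F2. Cyclobutenone F3 is freed from commercial 3-bromocyclobutanone with Bu3N. A chiral oxazaborolidinium triflimide (from the diphenylprolinol-derived o-tolyl oxazaborolidine and Tf2NH, CH2Cl2, −78 to −20 °C) should catalyse the endo cycloaddition, in which the vinyl terminus C5 bonds to the enone β-carbon and C7a to the α-carbon (ortho rule), giving the adduct F4. DBU in CH2Cl2 then moves the C3a=C4 double bond into conjugation to give 17. The catalyst enantiomer is chosen to deliver (6R,7S).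

Step 7. What may go wrong: deprotonation at the ring-fusion carbon C7 instead of C7', conjugate addition of the enolate to the electrophilic dienyl lactone of 7, or proton transfer from the more acidic product to unreacted enolate. The fallback runs from 14 back to 20 and joins the halves before the cyclobutanone exists. Cross-metathesis of 14 with vinylboronic acid pinacol ester (second-generation Grubbs catalyst RuCl2(=CHPh)(H2IMes)(PCy3), CH2Cl2, 40 °C) gives the (E)-alkenylboronate F5. Suzuki coupling with 7 at its C3 bromide (Pd(PPh3)4, K3PO4, THF/H2O, 50 °C) gives the dienyl amide F6. The keteniminium [2+2] of step 6 (Tf2O, collidine; then aq. NaHCO3) then closes ring A and the cyclobutanone together, the E geometry placing the butenolide trans to C5, to give 20.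

Further compounds
F1 | step 8 | tertiary cyclobutanol from 20 after C6'–C5' bond formation (C6'–OH, alkene C4'=C3a', C7a'–H of uncontrolled configuration) | CCC/C=C1\OC(=O)C2=C1CC[C@@H]3[C@H]4C5C(=O)O/C(=C\CCC)C5=CC[C@@]4(O)[C@@H]32
F2 | step 6 | (5Z)-5-butylidene-4-ethenylfuran-2(5H)-one | CCC/C=C1\OC(=O)C=C1C=C
F3 | step 6 | cyclobut-2-en-1-one | O=C1C=CC1
F4 | step 6 | endo Diels–Alder adduct (C3a=C4 alkene, C7a–H, cis-fused cyclobutanone on C6–C7) | CCC/C=C1\OC(=O)[C@@H]2C1=CC[C@@H]3CC(=O)[C@@H]32
F5 | step 7 | (E)-alkenylboronic acid pinacol ester of 14 (terminal CH replaced by C–Bpin) | CCC/C=C1\OC(=O)C(CC(=O)N2[C@H](C)CC[C@H]2C)=C1CC/C=C/B3OC(C)(C)C(C)(C)O3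
F6 | step 7 | dienyl amide: 14 with its terminal alkene carbon joined (E) to C3 of the 5-butylidene-4-ethenylbutenolide | CCC/C=C1\OC(=O)C(CC(=O)N2[C@H](C)CC[C@H]2C)=C1CC/C=C/C3=C(C=C)/C(=C/CCC)OC3=O
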